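## Retrosynthetic overview

1. The ten-membered ring is closed last, by ring-closing metathesis across C4=C5 of an open-chain triene (propenyl group on C6, 1,1-disubstituted olefin at C4).
2. The C8 ester comes from a Mitsunobu inversion of the 8-epi alcohol with (S)-2-methylbutanoic acid; the enal and the primary alcohol are unmasked from an acetal and a silyl ether.
3. The C7–C8 bond and the α-methylene lactone come from a chromium-mediated allylation of a β,γ-unsaturated aldehyde (fragment B: C8–C10, C14, C1–C4, C15) with a 3-(bromomethyl)butenolide (fragment A: C5–C7, C11–C13).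
4. Fragment A: butenolide by ring-closing metathesis of the 2-(bromomethyl)acrylate of a kinetically resolved dienol. Fragment B: Johnson–Claisen rearrangement, vinyllithium addition, Still–Wittig [2,3] shift (sets the C1=C10 geometry).
5. Ring order: five-membered lactone first (step 4), cyclodecadiene last (step 17).

Convention: C1–C15 are the germacrane positions of the target (C6 lactone O–CH, C7 ring fusion, C8 ester carbinol, C11=C13 exocyclic olefin, C12 lactone C=O, C14 CHO, C15 CH2OH); commodity reagents and catalysts are bought.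

## Fragment A (steps 1–4)

Step 1
Reactants: 1 (2E)-but-2-enal; 2 vinylmagnesium bromide
Product: 3 rac-(4E)-hexa-1,4-dien-3-ol
Conditions: THF, −78 to 0 °C; then H2O
Reagents that add atoms: none
Why: Grignard 1,2-addition to the enal carbonyl gives the racemic bis-allylic alcohol, whose carbinol centre (the future C6) is resolved in step 2.

Step 2
Reactants: 3 rac-(4E)-hexa-1,4-dien-3-ol
Product: 4 (3S,4E)-hexa-1,4-dien-3-ol
Conditions: Ti(OiPr)4 (0.1 equiv), D-(−)-diisopropyl tartrate (0.15 equiv), t-BuOOH (0.6 equiv), MS 4 Å, CH2Cl2, −20 °C, to about 55% conversion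
Reagents that add atoms: none
Why: Sharpless kinetic resolution: with the D-tartrate the propenyl group of the (R)-alcohol is epoxidised fast, while the (S)-alcohol, whose only matched olefin is the sluggish monosubstituted vinyl group, is recovered in high ee.

Step 3
Reactants: 4 (3S,4E)-hexa-1,4-dien-3-ol; 5 2-(bromomethyl)prop-2-enoic acid
Product: 6 (3S,4E)-hexa-1,4-dien-3-yl 2-(bromomethyl)prop-2-enoate
Conditions: DCC, DMAP (5 mol%), CH2Cl2, −10 to 0 °C
Reagents that add atoms: none
Why: Steglich esterification acylates the hydroxyl without touching the stereocentre, and low temperature with only catalytic DMAP spares the allylic bromide.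

Step 4
Reactants: 6 (3S,4E)-hexa-1,4-dien-3-yl 2-(bromomethyl)prop-2-enoate
Product: 7 (5R)-3-(bromomethyl)-5-[(1E)-prop-1-en-1-yl]furan-2(5H)-one
Conditions: second-generation Grubbs catalyst RuCl2(=CHPh)(H2IMes)(PCy3) (5 mol%), toluene (5 mM), 80 °C
Reagents that add atoms: none
Why: Ring-closing metathesis: the ruthenium carbene loads on the terminal vinyl group in preference to the internal propenyl group and closes onto the acrylate to give the butenolide with the stereocentre untouched; the minor 5-vinyl isomer from initiation at the propenyl group is removed by chromatography.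

## Fragment B (steps 5–13)

Step 5
Reactants: 8 2-methylidenepropane-1,3-diol
Product: 9 2-({[tert-butyl(dimethyl)silyl]oxy}methyl)prop-2-en-1-ol
Conditions: NaH (1 equiv), THF, 0 °C; then TBSCl (1 equiv), rt
Reagents that add atoms: tert-butyl(chloro)dimethylsilane, TBSCl (CC(C)(C)[Si](C)(C)Cl)
Why: Monosilylation of the symmetrical diol through its sparingly soluble monosodium alkoxide gives the mono-TBS ether selectively.

Step 6
Reactants: 9 2-({[tert-butyl(dimethyl)silyl]oxy}methyl)prop-2-en-1-ol
Product: 11 ethyl 4-({[tert-butyl(dimethyl)silyl]oxy}methyl)pent-4-enoate, via ketene acetal 10 (not isolated)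
Conditions: MeC(OEt)3 (5 equiv), EtCO2H (cat.), 140 °C, EtOH distilled off
Reagents that add atoms: triethyl orthoacetate (CC(OCC)(OCC)OCC)
Why: Johnson–Claisen rearrangement: the mixed ketene acetal undergoes a [3,3]-sigmatropic shift that builds the C2–C3 bond and leaves the 1,1-disubstituted C4 olefin with its CH2OTBS group in place.

Step 7
Reactants: 11 ethyl 4-({[tert-butyl(dimethyl)silyl]oxy}methyl)pent-4-enoate
Product: 12 4-({[tert-butyl(dimethyl)silyl]oxy}methyl)pent-4-enal
Conditions: i-Bu2AlH (1.1 equiv), CH2Cl2, −78 °C; then aqueous work-up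
Reagents that add atoms: none
Why: Partial ester reduction: the aluminium hemiacetal formed with one equivalent of hydride is stable at −78 °C and releases the aldehyde (C1) only on work-up.

Step 8
Reactants: 13 3,3-diethoxyprop-1-ene
Product: 14 2,3-dibromo-1,1-diethoxypropane
Conditions: Br2, CH2Cl2, −78 to 0 °C
Reagents that add atoms: bromine (BrBr)
Why: Electrophilic anti-addition of bromine to the vinyl group, with the acetal inert.

Step 9
Reactants: 14 2,3-dibromo-1,1-diethoxypropane
Product: 15 2-bromo-3,3-diethoxyprop-1-ene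
Conditions: t-BuOK, THF, 0 °C to rt
Reagents that add atoms: none
Why: E2 dehydrobromination removes the C2–H (acidified by bromine and the acetal) together with the primary bromide and gives the 2-bromoalkene.

Step 10
Reactants: 15 2-bromo-3,3-diethoxyprop-1-ene; 12 4-({[tert-butyl(dimethyl)silyl]oxy}methyl)pent-4-enal
Product: 17 rac-6-({[tert-butyl(dimethyl)silyl]oxy}methyl)-1,1-diethoxy-2-methylidenehept-6-en-3-ol, via vinyllithium reagent 16 (not isolated)
Conditions: 15, n-BuLi, THF, −78 °C; then 12, −78 °C; then H2O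
Reagents that add atoms: none
Why: Bromine–lithium exchange gives the α-lithioacrolein acetal, which adds 1,2 to the aldehyde; the new carbinol centre is racemic and is erased in step 12.

Step 11
Reactants: 17 rac-6-({[tert-butyl(dimethyl)silyl]oxy}methyl)-1,1-diethoxy-2-methylidenehept-6-en-3-ol
Product: 18 rac-tributyl[({6-({[tert-butyl(dimethyl)silyl]oxy}methyl)-1,1-diethoxy-2-methylidenehept-6-en-3-yl}oxy)methyl]stannane
Conditions: KH, THF, 0 °C; then Bu3SnCH2I, rt
Reagents that add atoms: tributyl(iodomethyl)stannane (CCCC[Sn](CCCC)(CCCC)CI)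
Why: Williamson etherification of the potassium alkoxide with the highly SN2-reactive iodomethylstannane.

Step 12
Reactants: 18 rac-tributyl[({6-({[tert-butyl(dimethyl)silyl]oxy}methyl)-1,1-diethoxy-2-methylidenehept-6-en-3-yl}oxy)methyl]stannane
Product: 20 (3E)-7-({[tert-butyl(dimethyl)silyl]oxy}methyl)-3-(diethoxymethyl)octa-3,7-dien-1-ol, via lithiomethyl ether 19 (not isolated)
Conditions: n-BuLi, THF, −78 °C; then H2O
Reagents that add atoms: none
Why: Tin–lithium exchange triggers the Still–Wittig [2,3]-sigmatropic rearrangement, in which allylic strain with the 2-substituent holds the chain pseudo-axial so that the new CH2CH2OH arm (C9–C8) ends up cis to the C2 chain, the ring-cis C1=C10 geometry of the target.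

Step 13
Reactants: 20 (3E)-7-({[tert-butyl(dimethyl)silyl]oxy}methyl)-3-(diethoxymethyl)octa-3,7-dien-1-ol
Product: 21 (3E)-7-({[tert-butyl(dimethyl)silyl]oxy}methyl)-3-(diethoxymethyl)octa-3,7-dienal
Conditions: Dess–Martin periodinane, pyridine, CH2Cl2, 0 °C; used at once
Reagents that add atoms: none
Why: Buffered Dess–Martin oxidation gives the β,γ-unsaturated aldehyde (C8) without acetal loss or migration of the olefin into conjugation.

## Union and endgame (steps 14–17)

Step 14
Reactants: 7 (5R)-3-(bromomethyl)-5-[(1E)-prop-1-en-1-yl]furan-2(5H)-one; 21 (3E)-7-({[tert-butyl(dimethyl)silyl]oxy}methyl)-3-(diethoxymethyl)octa-3,7-dienal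
Product: 23 (4R,5R)-4-[(1S,3E)-7-({[tert-butyl(dimethyl)silyl]oxy}methyl)-3-(diethoxymethyl)-1-hydroxyocta-3,7-dien-1-yl]-3-methylidene-5-[(1E)-prop-1-en-1-yl]oxolan-2-one, via allylchromium reagent 22 (not isolated)
Conditions: CrCl2 (3 equiv), THF, 0 °C to rt; then H2O
Reagents that add atoms: none
Why: Nozaki–Hiyama allylation: the allylchromium reagent formed by divalent chromium adds through its γ-carbon in a chair Zimmerman–Traxler transition state, anti to the propenyl group (trans lactone, C7 R) and, with the allyl geometry locked in the ring, anti in the crotylation sense (C8 S, the 8-epi alcohol), unveiling the α-methylene lactone.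

Step 15
Reactants: 23 (4R,5R)-4-[(1S,3E)-7-({[tert-butyl(dimethyl)silyl]oxy}methyl)-3-(diethoxymethyl)-1-hydroxyocta-3,7-dien-1-yl]-3-methylidene-5-[(1E)-prop-1-en-1-yl]oxolan-2-one; 24 (2S)-2-methylbutanoic acid
Product: 25 (1R,3E)-7-({[tert-butyl(dimethyl)silyl]oxy}methyl)-3-(diethoxymethyl)-1-{(2R,3R)-4-methylidene-5-oxo-2-[(1E)-prop-1-en-1-yl]oxolan-3-yl}octa-3,7-dien-1-yl (2S)-2-methylbutanoate
Conditions: PPh3, DIAD, toluene, 0 °C to rt
Reagents that add atoms: none
Why: Mitsunobu esterification: SN2 displacement of the alkoxyphosphonium ion by the carboxylate inverts C8 to the required R configuration under neutral conditions that leave the acid's α-centre and the lactone untouched.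

Step 16
Reactants: 25 (1R,3E)-7-({[tert-butyl(dimethyl)silyl]oxy}methyl)-3-(diethoxymethyl)-1-{(2R,3R)-4-methylidene-5-oxo-2-[(1E)-prop-1-en-1-yl]oxolan-3-yl}octa-3,7-dien-1-yl (2S)-2-methylbutanoate
Product: 26 (1R,3E)-3-formyl-7-(hydroxymethyl)-1-{(2R,3R)-4-methylidene-5-oxo-2-[(1E)-prop-1-en-1-yl]oxolan-3-yl}octa-3,7-dien-1-yl (2S)-2-methylbutanoate
Conditions: aq. HF (5%), MeCN, 0 °C to rt
Reagents that add atoms: water (O)
Why: Aqueous acid hydrolyses the allylic acetal to the enal (the more stable geometry, unchanged) and cleaves the primary silyl ether, while the esters and the α-methylene lactone survive.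

Step 17
Reactants: 26 (1R,3E)-3-formyl-7-(hydroxymethyl)-1-{(2R,3R)-4-methylidene-5-oxo-2-[(1E)-prop-1-en-1-yl]oxolan-3-yl}octa-3,7-dien-1-yl (2S)-2-methylbutanoate
Product: 27 (3aR,4R,6E,10E,11aR)-6-formyl-10-(hydroxymethyl)-3-methylidene-2-oxo-2,3,3a,4,5,8,9,11a-octahydrocyclodeca[b]furan-4-yl (2S)-2-methylbutanoate
Conditions: second-generation Hoveyda–Grubbs catalyst RuCl2(=CH-2-(i-PrO)C6H4)(H2IMes) (10 mol%), 1,4-benzoquinone (20 mol%), toluene (1 mM), 80 °C
Reagents that add atoms: none
Why: Ring-closing metathesis between the propenyl group and the 1,1-disubstituted allylic-alcohol olefin closes the ten-membered ring with loss of propene, the trisubstituted C4=C5 olefin being expected in the less strained ring-cis geometry (C6 cis to C3) and the electron-poor enal and α-methylene lactone olefins staying spectators.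

## Compound list

1 | (2E)-but-2-enal | C/C=C/C=O | starting material
2 | vinylmagnesium bromide | C=C[Mg]Br | starting material
3 | rac-(4E)-hexa-1,4-dien-3-ol | C=CC(O)/C=C/C | intermediate
4 | (3S,4E)-hexa-1,4-dien-3-ol | C=C[C@H](O)/C=C/C | intermediate
5 | 2-(bromomethyl)prop-2-enoic acid | C=C(CBr)C(=O)O | starting material
6 | (3S,4E)-hexa-1,4-dien-3-yl 2-(bromomethyl)prop-2-enoate | C=C[C@H](OC(=O)C(=C)CBr)/C=C/C | intermediate
7 | (5R)-3-(bromomethyl)-5-[(1E)-prop-1-en-1-yl]furan-2(5H)-one | BrCC1=C[C@@H](/C=C/C)OC1=O | intermediate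
8 | 2-methylidenepropane-1,3-diol | C=C(CO)CO | starting material
9 | 2-({[tert-butyl(dimethyl)silyl]oxy}methyl)prop-2-en-1-ol | C=C(CO)CO[Si](C)(C)C(C)(C)C | intermediate
10 | tert-butyl[(2-{[(1-ethoxyethenyl)oxy]methyl}prop-2-en-1-yl)oxy]dimethylsilane (ketene acetal, not isolated) | C=C(OCC)OCC(=C)CO[Si](C)(C)C(C)(C)C | intermediate
11 | ethyl 4-({[tert-butyl(dimethyl)silyl]oxy}methyl)pent-4-enoate | CCOC(=O)CCC(=C)CO[Si](C)(C)C(C)(C)C | intermediate
12 | 4-({[tert-butyl(dimethyl)silyl]oxy}methyl)pent-4-enal | O=CCCC(=C)CO[Si](C)(C)C(C)(C)C | intermediate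
13 | 3,3-diethoxyprop-1-ene (acrolein diethyl acetal) | C=CC(OCC)OCC | starting material
14 | 2,3-dibromo-1,1-diethoxypropane (racemic) | CCOC(OCC)C(Br)CBr | intermediate
15 | 2-bromo-3,3-diethoxyprop-1-ene | C=C(Br)C(OCC)OCC | intermediate
16 | (3,3-diethoxyprop-1-en-2-yl)lithium (not isolated) | [Li]C(=C)C(OCC)OCC | intermediate
17 | rac-6-({[tert-butyl(dimethyl)silyl]oxy}methyl)-1,1-diethoxy-2-methylidenehept-6-en-3-ol | CCOC(OCC)C(=C)C(O)CCC(=C)CO[Si](C)(C)C(C)(C)C | intermediate
18 | rac-tributyl[({6-({[tert-butyl(dimethyl)silyl]oxy}methyl)-1,1-diethoxy-2-methylidenehept-6-en-3-yl}oxy)methyl]stannane | CCCC[Sn](CCCC)(CCCC)COC(CCC(=C)CO[Si](C)(C)C(C)(C)C)C(=C)C(OCC)OCC | intermediate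
19 | rac-[({6-({[tert-butyl(dimethyl)silyl]oxy}methyl)-1,1-diethoxy-2-methylidenehept-6-en-3-yl}oxy)methyl]lithium (not isolated) | [Li]COC(CCC(=C)CO[Si](C)(C)C(C)(C)C)C(=C)C(OCC)OCC | intermediate
20 | (3E)-7-({[tert-butyl(dimethyl)silyl]oxy}methyl)-3-(diethoxymethyl)octa-3,7-dien-1-ol (CH2CH2OH arm cis to the C5 chain) | OCC/C(C(OCC)OCC)=C\CCC(=C)CO[Si](C)(C)C(C)(C)C | intermediate
21 | (3E)-7-({[tert-butyl(dimethyl)silyl]oxy}methyl)-3-(diethoxymethyl)octa-3,7-dienal | O=CC/C(C(OCC)OCC)=C\CCC(=C)CO[Si](C)(C)C(C)(C)C | intermediate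
22 | dichloro({(5R)-2-oxo-5-[(1E)-prop-1-en-1-yl]-2,5-dihydrofuran-3-yl}methyl)chromium (not isolated) | Cl[Cr](Cl)CC1=C[C@@H](/C=C/C)OC1=O | intermediate
23 | (4R,5R)-4-[(1S,3E)-7-({[tert-butyl(dimethyl)silyl]oxy}methyl)-3-(diethoxymethyl)-1-hydroxyocta-3,7-dien-1-yl]-3-methylidene-5-[(1E)-prop-1-en-1-yl]oxolan-2-one | C=C1C(=O)O[C@H](/C=C/C)[C@H]1[C@@H](O)C/C(C(OCC)OCC)=C\CCC(=C)CO[Si](C)(C)C(C)(C)C | intermediate
24 | (2S)-2-methylbutanoic acid | CC[C@H](C)C(=O)O | starting material
25 | (1R,3E)-7-({[tert-butyl(dimethyl)silyl]oxy}methyl)-3-(diethoxymethyl)-1-{(2R,3R)-4-methylidene-5-oxo-2-[(1E)-prop-1-en-1-yl]oxolan-3-yl}octa-3,7-dien-1-yl (2S)-2-methylbutanoate | C=C1C(=O)O[C@H](/C=C/C)[C@H]1[C@H](OC(=O)[C@@H](C)CC)C/C(C(OCC)OCC)=C\CCC(=C)CO[Si](C)(C)C(C)(C)C | intermediate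
26 | (1R,3E)-3-formyl-7-(hydroxymethyl)-1-{(2R,3R)-4-methylidene-5-oxo-2-[(1E)-prop-1-en-1-yl]oxolan-3-yl}octa-3,7-dien-1-yl (2S)-2-methylbutanoate | C=C1C(=O)O[C@H](/C=C/C)[C@H]1[C@H](OC(=O)[C@@H](C)CC)C/C(C=O)=C\CCC(=C)CO | intermediate
27 | (3aR,4R,6E,10E,11aR)-6-formyl-10-(hydroxymethyl)-3-methylidene-2-oxo-2,3,3a,4,5,8,9,11a-octahydrocyclodeca[b]furan-4-yl (2S)-2-methylbutanoate | C=C1C(=O)O[C@@H]2/C=C(/CO)CC/C=C(/C=O)C[C@@H](OC(=O)[C@@H](C)CC)[C@@H]12 | target

## Step count and risks

Total step count: 17 (fragment A 4 steps, fragment B 9 steps including the two-step side branch 13 → 15, union and endgame 4 steps).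
Longest linear sequence: 11 steps (steps 5, 6, 7, 10, 11, 12, 13, 14, 15, 16, 17, from 8 to 27), about 65% of the total.

Steps most likely to fail:

Step 17 (ring-closing metathesis). Neither olefin partner is a simple terminal alkene, the ring is a strained medium ring, the geometry of the new trisubstituted olefin is not guaranteed, and the free aldehyde and allylic alcohol may shorten catalyst life. The fallback sets out from 25 and comes back at 27. The ring is closed before unmasking, on the fully protected triene, with the more reactive molybdenum alkylidene Mo(=N-2,6-i-Pr2C6H3)(=CHCMe2Ph)[OCMe(CF3)2]2 (benzene, 1 mM, 60 °C), which tolerates acetal, silyl ether and esters but not free CHO or OH. This gives the protected macrocycle (3aR,4R,6E,10E,11aR)-10-({[tert-butyl(dimethyl)silyl]oxy}methyl)-6-(diethoxymethyl)-3-methylidene-2-oxo-2,3,3a,4,5,8,9,11a-octahydrocyclodeca[b]furan-4-yl (2S)-2-methylbutanoate F3. Aqueous HF in MeCN then releases the aldehyde and the alcohol to give 27.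

Step 15 (Mitsunobu inversion). The carbinol is hindered by the branched C7 and has allylic β-hydrogens on both sides, so elimination can compete with substitution by the weakly acidic, α-branched acid. The fallback sets out from 23 and comes back at 25. The hydroxyl is activated separately with ClCH2SO2Cl and pyridine (CH2Cl2, 0 °C) to give (1S,3E)-7-({[tert-butyl(dimethyl)silyl]oxy}methyl)-3-(diethoxymethyl)-1-{(2R,3S)-4-methylidene-5-oxo-2-[(1E)-prop-1-en-1-yl]oxolan-3-yl}octa-3,7-dien-1-yl chloromethanesulfonate F2. This is displaced with inversion by the caesium salt of 24 (from 24 and Cs2CO3; 18-crown-6, toluene, 60 °C) to give 25.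

Step 14 (fragment union). Aldehyde 21 can slip into conjugation, the allylmetal can dimerise reductively, and the selectivity at C8 rests on a closed transition state. The fallback sets out from 7 and comes back at 23. Bromide 7 is converted with B2pin2 and Pd2(dba)3 (toluene, 50 °C, no base) into the isolable allylboronate (5R)-3-[(4,4,5,5-tetramethyl-1,3,2-dioxaborolan-2-yl)methyl]-5-[(1E)-prop-1-en-1-yl]furan-2(5H)-one F1. F1 is then combined with 21 in a salt-free thermal allylboration (toluene, 60 °C, aqueous work-up), which passes through the same chair arrangement and gives 23.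

## Further compounds

F1 | step 14 | (5R)-3-[(4,4,5,5-tetramethyl-1,3,2-dioxaborolan-2-yl)methyl]-5-[(1E)-prop-1-en-1-yl]furan-2(5H)-one | CC1(C)OB(CC2=C[C@@H](/C=C/C)OC2=O)OC1(C)C
F2 | step 15 | (1S,3E)-7-({[tert-butyl(dimethyl)silyl]oxy}methyl)-3-(diethoxymethyl)-1-{(2R,3S)-4-methylidene-5-oxo-2-[(1E)-prop-1-en-1-yl]oxolan-3-yl}octa-3,7-dien-1-yl chloromethanesulfonate | C=C1C(=O)O[C@H](/C=C/C)[C@H]1[C@@H](OS(=O)(=O)CCl)C/C(C(OCC)OCC)=C\CCC(=C)CO[Si](C)(C)C(C)(C)C
F3 | step 17 | (3aR,4R,6E,10E,11aR)-10-({[tert-butyl(dimethyl)silyl]oxy}methyl)-6-(diethoxymethyl)-3-methylidene-2-oxo-2,3,3a,4,5,8,9,11a-octahydrocyclodeca[b]furan-4-yl (2S)-2-methylbutanoate | C=C1C(=O)O[C@@H]2/C=C(/CO[Si](C)(C)C(C)(C)C)CC/C=C(/C(OCC)OCC)C[C@@H](OC(=O)[C@@H](C)CC)[C@@H]12
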